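## Structural features

Isoamoritin (17) is a flavanone: ring A (C4a, C5, C6, C7, C8, C8a) is fused to the dihydropyranone ring C (O1, C2, C3, C4), and the aryl ring B sits on C2. C2 is the only stereocentre (S); it is benzylic, bonded to O1 and β to the C4 carbonyl, so base can erase it by E1cB opening to the 2′-hydroxychalcone and re-closure. Ring A is a fully substituted phloroglucinol with OH at C5 and C7 and prenyl (3-methylbut-2-enyl) groups at C6 and C8; before ring C is attached this pattern is C2v-symmetric, so either oxygen next to C4a can become O1. Ring B carries 3′-OH, 4′-OMe and a 5′-prenyl group, so the prenyl is ortho to the methylated oxygen and meta to the free hydroxyl. The fragile parts are the three trisubstituted alkenes (no hydrogenation, no halogen or peracid electrophiles, and acid can add a neighbouring OH across them to give chromans), the base-labile C2 configuration and the free phenols. The real difficulty is to fix C2 as one enantiomer in a ring whose obvious closure is reversible, while joining two electron-rich rings that each carry regiodefined prenyl groups. The key step exploits the fact that C2 is at once the stereocentre, the B–C junction and, once C2=C3 is present, the β-carbon of the vinylogous ester O1–C2=C3–C4=O. In one sentence: the route is an enantioselective rhodium-catalysed 1,4-addition of a prenylated arylboronic acid to an achiral 6,8-diprenylchromone, forming the C2–C1′ bond.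

## Logic of the disconnections

17 ⇒ 16. The three phenolic O–CH2OCH3 bonds (O5, O7, O3′) are cut. A free 7-OH would be deprotonated in the key step and turn the acceptor into an unreactive vinylogous carboxylate, so the phenols are masked until the end. The gain is a single final unmasking. The demand is an acidic, base-free cleavage that spares the prenyl groups and C2.

16 ⇒ 5 + 15. The C2–C1′ bond is cut. It is the bond at the only stereocentre and the junction of the two halves, and cutting it leaves a flat, achiral bicyclic acceptor and an achiral aryl nucleophile. The gain is full convergence, and the stereocentre is made in an irreversible C–C bond formation instead of a reversible C–O closure. The demand is a catalyst that distinguishes the two faces of C2=C3 in 5, adds 1,4 and not 1,2, and ignores three prenyl alkenes.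

5 ⇒ 3 (through 4). The O1–C2 and C2–C3 bonds are cut, which removes one carbon (C2). Because the ring of 3 is symmetric apart from its protecting groups, only one annulation product is possible. The gain is that ring C comes from an acetyl group in one operation. The demand is that ring closure and amine loss proceed without loss of the acetal groups.

3 ⇒ 2 ⇒ 1. Two O–CH2OCH3 bonds are cut, then the two ring C–CH2 bonds at the future C6 and C8. These carbons are the only nucleophilic ring positions of 1, so both prenyl groups can be placed by direct C-alkylation. The gain is the fully substituted ring A in two steps from a commodity phenol. The demand is C- over O-alkylation and a stop at two alkyl groups.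

15 ⇒ 12. The C1′–B bond is cut to a C–Br bond. The gain is a stable, storable precursor. The demand is halogen–metal exchange faster than deprotonation at the benzylic/allylic CH2.

12 ⇒ 11 ⇒ 9. The O4′–CH3 bond is cut, then the C5′–CH2 bond by a retro-[3,3] shift onto O4′. The oxygen that delivers the prenyl group is the one that is methylated afterwards, which fixes the pattern (prenyl ortho to OMe) that direct substitution cannot give. The gain is complete regiocontrol, since only one ortho position is free. The demand is a tertiary allyl ether on O4′ and a free O4′ after the shift.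

9 ⇒ 8 ⇒ 7 ⇒ 6. The O4′–C(CH3)2 bond, the C1′–Br bond and the O3′–CH2OCH3 bond are cut in turn. The free hydroxyl directs bromine para to itself, which is exactly C1′. The gain is a start from catechol. The demand is mono-protection of a symmetric diol and kinetic attack at the substituted allyl terminus.

## Other disconnections considered

Alternative 1: the first idea is to cut O1–C2, and before that C2=C3. Forward, Claisen–Schmidt condensation of 3 with 4-methoxy-3-(methoxymethoxy)-5-(3-methylbut-2-en-1-yl)benzaldehyde A1 would give the 2′-hydroxychalcone A2, which is closed by a 6-endo oxa-Michael addition under a chiral catalyst. The closure is the microscopic reverse of the E1cB opening that racemises flavanones, so any catalyst that sets C2 can also unset it. The adding phenol in A2 is hydrogen-bonded to the carbonyl and flanked by a prenyl group, and highly selective variants depend on an extra activating ester at C3 that must be added and removed. A1 needs as many steps as 15, so nothing is saved.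

Alternative 2: cut O1–C2 with inversion. Forward, an asymmetric acetate aldol between 3 and A1 would give the (3R)-β-hydroxy ketone A3, and a Mitsunobu cyclisation would give the 2S ether. The carbinol carbon of A3 is benzylic and para to the 4′-methoxy group, so the activated alcohol is expected to ionise; this leaks stereochemistry and eliminates to A2. Two stereo-relevant operations replace one, and the nucleophile is a hindered, chelated phenol.

Alternative 3: cut C2–H. Forward, oxidative cyclisation of A2 would give the flavone A4, which is reduced by an enantioselective conjugate reduction or hydrogenation. The oxidants that convert chalcones into flavones attack prenyl groups, hydrogenation catalysts cannot be expected to spare three trisubstituted alkenes or to stop at the ketone, and the β-aryl-β-alkoxy enone is a poor hydride acceptor. The stereo-defining step comes after a longer, linear sequence.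

Key step: step 10

Assumption: the diene enantiomer that gives (S)-3-arylcyclohexanones from 2-cyclohexenone (taken to be the (S,S)-diene) is assumed to deliver aryl to the Re face of C2 of 5, the spatially equivalent face; if a model addition shows the opposite sense, the (R,R)-diene is used with no other change.

## Route

Step 1
Reactants: 1 1-(2,4,6-trihydroxyphenyl)ethan-1-one
Product: 2 1-[2,4,6-trihydroxy-3,5-bis(3-methylbut-2-en-1-yl)phenyl]ethan-1-one
Conditions: prenyl bromide (2.2 equiv), 10% aq. KOH, 0 °C → rt; then 1 M HCl
Reagents that add atoms: prenyl bromide (1-bromo-3-methylbut-2-ene), CC(C)=CCBr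
Why: Phenoxide C-alkylation of an acylphloroglucinol: C3 and C5 are the only nucleophilic ring carbons, and in water the hydrogen-bonded oxygens are shielded so the soft allylic bromide reacts at carbon. The yield should be modest because mono- and geminal dialkylation compete.

Step 2
Reactants: 2 1-[2,4,6-trihydroxy-3,5-bis(3-methylbut-2-en-1-yl)phenyl]ethan-1-one
Product: 3 1-[2-hydroxy-4,6-bis(methoxymethoxy)-3,5-bis(3-methylbut-2-en-1-yl)phenyl]ethan-1-one
Conditions: MOMCl (2.3 equiv), iPr2NEt (3 equiv), CH2Cl2, 0 °C → rt
Reagents that add atoms: chloromethyl methyl ether, COCCl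
Why: O-Alkylation with an α-chloro ether: the para hydroxyl and one ortho hydroxyl react, while the last ortho hydroxyl is held in a strong hydrogen bond to the acetyl carbonyl and should stay free for the ring closure.

Step 3
Reactants: 3 1-[2-hydroxy-4,6-bis(methoxymethoxy)-3,5-bis(3-methylbut-2-en-1-yl)phenyl]ethan-1-one
Product: 5 5,7-bis(methoxymethoxy)-6,8-bis(3-methylbut-2-en-1-yl)-4H-chromen-4-one, via enaminone 4 (not isolated)
Conditions: DMF-DMA (3 equiv), toluene, 90 °C; then AcOH (2 equiv), 60 °C
Reagents that add atoms: N,N-dimethylformamide dimethyl acetal, COC(OC)N(C)C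
Why: Enaminone route to chromones: amide-acetal condensation at the acetyl methyl gives 4, then acid-promoted addition of the free ortho phenol to the β-carbon and loss of dimethylamine close the pyranone. The symmetry of 2 means only one chromone can form.

Step 4
Reactants: 6 benzene-1,2-diol (catechol)
Product: 7 2-(methoxymethoxy)phenol
Conditions: NaH (1.0 equiv), THF, 0 °C; MOMCl (1.0 equiv), 0 °C → rt
Reagents that add atoms: chloromethyl methyl ether, COCCl
Why: Mono-alkylation of the catechol mono-anion: the second hydroxyl is much less acidic once the first is ionised, so the mono-ether should dominate and is separable from diol and bis-ether.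

Step 5
Reactants: 7 2-(methoxymethoxy)phenol
Product: 8 4-bromo-2-(methoxymethoxy)phenol
Conditions: NBS (1.0 equiv), MeCN, −20 → 0 °C
Reagents that add atoms: N-bromosuccinimide, O=C1CCC(=O)N1Br
Why: Electrophilic aromatic bromination: the free hydroxyl is the stronger donor and directs para to itself (C4), which becomes C1′ of ring B.

Step 6
Reactants: 8 4-bromo-2-(methoxymethoxy)phenol
Product: 9 4-bromo-2-(methoxymethoxy)-1-[(2-methylbut-3-en-2-yl)oxy]benzene
Conditions: tert-butyl 2-methylbut-3-en-2-yl carbonate (1.5 equiv), Pd(PPh3)4 (3 mol %), THF, 0 °C → rt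
Reagents that add atoms: tert-butyl (2-methylbut-3-en-2-yl) carbonate, C=CC(C)(C)OC(=O)OC(C)(C)C
Why: Tsuji–Trost O-allylation: the phenoxide attacks the 1,1-dimethyl-π-allylpalladium at its substituted terminus under kinetic control to give the tertiary aryl ether. The electron-rich C–Br bond should be inert to Pd(0)/PPh3 at this temperature.

Step 7
Reactants: 9 4-bromo-2-(methoxymethoxy)-1-[(2-methylbut-3-en-2-yl)oxy]benzene
Product: 11 4-bromo-2-(methoxymethoxy)-6-(3-methylbut-2-en-1-yl)phenol, via ortho-dienone 10 (not isolated)
Conditions: toluene, 110 °C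
Reagents that add atoms: none
Why: Aromatic Claisen [3,3] rearrangement: the terminal CH2 bonds to C6, the only free ortho carbon, with allylic transposition, so the tertiary ether becomes the linear prenyl group. Tautomerisation of 10 restores the arene.

Step 8
Reactants: 11 4-bromo-2-(methoxymethoxy)-6-(3-methylbut-2-en-1-yl)phenol
Product: 12 5-bromo-2-methoxy-1-(methoxymethoxy)-3-(3-methylbut-2-en-1-yl)benzene
Conditions: MeI (2 equiv), K2CO3 (2 equiv), DMF, rt
Reagents that add atoms: iodomethane, CI
Why: Williamson methylation of the phenol released by the rearrangement; this places the methyl group on the oxygen between the prenyl and OMOM groups.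

Step 9
Reactants: 12 5-bromo-2-methoxy-1-(methoxymethoxy)-3-(3-methylbut-2-en-1-yl)benzene
Product: 15 [4-methoxy-3-(methoxymethoxy)-5-(3-methylbut-2-en-1-yl)phenyl]boronic acid, via aryllithium 13 (not isolated), via lithium triisopropyl arylborate 14 (not isolated)
Conditions: n-BuLi (1.05 equiv), THF, −78 °C; B(OiPr)3 (1.5 equiv), −78 → 0 °C; 1 M HCl to pH 5–6, 0 °C
Reagents that add atoms: triisopropyl borate, CC(C)OB(OC(C)C)OC(C)C; water, O
Why: Bromine–lithium exchange (faster than ortho-lithiation or benzylic deprotonation at −78 °C), borylation of the aryllithium and mild hydrolysis. The controlled pH keeps the MOM ether.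

Step 10
Reactants: 5 5,7-bis(methoxymethoxy)-6,8-bis(3-methylbut-2-en-1-yl)-4H-chromen-4-one; 15 [4-methoxy-3-(methoxymethoxy)-5-(3-methylbut-2-en-1-yl)phenyl]boronic acid
Product: 16 (2S)-2-[4-methoxy-3-(methoxymethoxy)-5-(3-methylbut-2-en-1-yl)phenyl]-5,7-bis(methoxymethoxy)-6,8-bis(3-methylbut-2-en-1-yl)-2,3-dihydro-4H-chromen-4-one
Conditions: [RhCl(C2H4)2]2 (2.5 mol %), (S,S)-Ph-bod* [(1S,4S)-2,5-diphenylbicyclo[2.2.2]octa-2,5-diene] (5.5 mol %), aq. KOH (10 mol %), 15 (2.0 equiv), 1,4-dioxane/H2O (10:1), 40 °C
Reagents that add atoms: none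
Why: This is a Hayashi–Miyaura rhodium-catalysed asymmetric 1,4-addition of an arylboronic acid, a reaction type established for chromones. Transmetalation of 15 to the hydroxo-rhodium(I)–diene complex gives an aryl–rhodium species; the C2=C3 bond of 5 coordinates, the aryl group migrates to C2 to form an oxa-π-allyl rhodium enolate, and water protonates C3 and regenerates Rh–OH. No ring is closed, because the pyranone ring is already present, so no question of closure mode or reversibility arises. The only new stereocentre, C2, is set by the C2-symmetric diene, which lets the planar chromone bind through one enantioface; delivery of aryl to the Re face of C2 (O1 > C3 > H) gives 2S. The step needs 1,4- over 1,2-addition, inertness of the three prenyl alkenes and no erosion of configuration afterwards. Aryl–Rh(I) inserts only into the polarised, carbonyl-conjugated C2=C3 bond, the trisubstituted unactivated prenyl alkenes neither bind nor insert, and the C4 carbonyl of 16 is shielded by the 5-OMOM group and deactivated by donation from O5 and O7. The excess boronic acid buffers the hydroxide as borate, and O1 of the electron-rich ring A is a poor leaving group, so retro-oxa-Michael opening of 16 should be slow. The C–C bond formed is irreversible, unlike the C–O bond of a chalcone cyclisation.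

Step 11
Reactants: 16 (2S)-2-[4-methoxy-3-(methoxymethoxy)-5-(3-methylbut-2-en-1-yl)phenyl]-5,7-bis(methoxymethoxy)-6,8-bis(3-methylbut-2-en-1-yl)-2,3-dihydro-4H-chromen-4-one
Product: 17 isoamoritin, (2S)-5,7-dihydroxy-2-[3-hydroxy-4-methoxy-5-(3-methylbut-2-en-1-yl)phenyl]-6,8-bis(3-methylbut-2-en-1-yl)-2,3-dihydro-4H-chromen-4-one
Conditions: 3 M aq. HCl/MeOH (1:5), 50 °C, short reaction time
Reagents that add atoms: none
Why: Acid-catalysed acetal exchange with methanol frees the three phenols. Acid does not trigger the E1cB ring opening, so C2 should keep its configuration, and a short exposure limits addition of the freed hydroxyls to the prenyl groups.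

## Compound list

1 | 1-(2,4,6-trihydroxyphenyl)ethan-1-one (2,4,6-trihydroxyacetophenone) | CC(=O)c1c(O)cc(O)cc1O | starting material
2 | 1-[2,4,6-trihydroxy-3,5-bis(3-methylbut-2-en-1-yl)phenyl]ethan-1-one | CC(=O)c1c(O)c(CC=C(C)C)c(O)c(CC=C(C)C)c1O | intermediate
3 | 1-[2-hydroxy-4,6-bis(methoxymethoxy)-3,5-bis(3-methylbut-2-en-1-yl)phenyl]ethan-1-one | CC(=O)c1c(O)c(CC=C(C)C)c(OCOC)c(CC=C(C)C)c1OCOC | intermediate
4 | (E)-3-(dimethylamino)-1-[2-hydroxy-4,6-bis(methoxymethoxy)-3,5-bis(3-methylbut-2-en-1-yl)phenyl]prop-2-en-1-one | CN(C)/C=C/C(=O)c1c(O)c(CC=C(C)C)c(OCOC)c(CC=C(C)C)c1OCOC | intermediate (not isolated)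
5 | 5,7-bis(methoxymethoxy)-6,8-bis(3-methylbut-2-en-1-yl)-4H-chromen-4-one | O=c1ccoc2c(CC=C(C)C)c(OCOC)c(CC=C(C)C)c(OCOC)c12 | intermediate
6 | benzene-1,2-diol (catechol) | Oc1ccccc1O | starting material
7 | 2-(methoxymethoxy)phenol | COCOc1ccccc1O | intermediate
8 | 4-bromo-2-(methoxymethoxy)phenol | COCOc1cc(Br)ccc1O | intermediate
9 | 4-bromo-2-(methoxymethoxy)-1-[(2-methylbut-3-en-2-yl)oxy]benzene | COCOc1cc(Br)ccc1OC(C)(C)C=C | intermediate
10 | 4-bromo-2-(methoxymethoxy)-6-(3-methylbut-2-en-1-yl)cyclohexa-2,4-dien-1-one | O=C1C(OCOC)=CC(Br)=CC1CC=C(C)C | intermediate (not isolated)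
11 | 4-bromo-2-(methoxymethoxy)-6-(3-methylbut-2-en-1-yl)phenol | COCOc1cc(Br)cc(CC=C(C)C)c1O | intermediate
12 | 5-bromo-2-methoxy-1-(methoxymethoxy)-3-(3-methylbut-2-en-1-yl)benzene | COCOc1cc(Br)cc(CC=C(C)C)c1OC | intermediate
13 | [4-methoxy-3-(methoxymethoxy)-5-(3-methylbut-2-en-1-yl)phenyl]lithium | [Li]c1cc(CC=C(C)C)c(OC)c(OCOC)c1 | intermediate (not isolated)
14 | lithium triisopropoxy[4-methoxy-3-(methoxymethoxy)-5-(3-methylbut-2-en-1-yl)phenyl]borate | [Li+].CC(C)O[B-](OC(C)C)(OC(C)C)c1cc(CC=C(C)C)c(OC)c(OCOC)c1 | intermediate (not isolated)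
15 | [4-methoxy-3-(methoxymethoxy)-5-(3-methylbut-2-en-1-yl)phenyl]boronic acid | COCOc1cc(B(O)O)cc(CC=C(C)C)c1OC | intermediate
16 | (2S)-2-[4-methoxy-3-(methoxymethoxy)-5-(3-methylbut-2-en-1-yl)phenyl]-5,7-bis(methoxymethoxy)-6,8-bis(3-methylbut-2-en-1-yl)-2,3-dihydro-4H-chromen-4-one | COc1c(OCOC)cc([C@@H]2CC(=O)c3c(OCOC)c(CC=C(C)C)c(OCOC)c(CC=C(C)C)c3O2)cc1CC=C(C)C | intermediate
17 | isoamoritin, (2S)-5,7-dihydroxy-2-[3-hydroxy-4-methoxy-5-(3-methylbut-2-en-1-yl)phenyl]-6,8-bis(3-methylbut-2-en-1-yl)-2,3-dihydro-4H-chromen-4-one | COc1c(O)cc([C@@H]2CC(=O)c3c(O)c(CC=C(C)C)c(O)c(CC=C(C)C)c3O2)cc1CC=C(C)C | target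

## Step count and least certain steps

Total: 11 steps. Longest linear sequence: 8 steps (steps 4–9, 10, 11 from catechol); the ring-A branch is 3 steps (steps 1–3) before the union.

**Step 10 (key step).** The most likely failure is slow carbometalation of the electron-rich vinylogous ester, so that protodeboronation of the electron-rich boronic acid outruns the addition; a second risk is base-mediated opening and re-closure of the product, which would lower the enantiomeric purity. The fallback abandons the C2–C1′ bond formation, sets out from 12 and 3, and returns at 16. Bromine–lithium exchange on 12 and quenching with DMF should give 4-methoxy-3-(methoxymethoxy)-5-(3-methylbut-2-en-1-yl)benzaldehyde F1 (the same compound as A1). Claisen–Schmidt condensation of F1 with 3 (KOH, EtOH/H2O) should give (E)-1-[2-hydroxy-4,6-bis(methoxymethoxy)-3,5-bis(3-methylbut-2-en-1-yl)phenyl]-3-[4-methoxy-3-(methoxymethoxy)-5-(3-methylbut-2-en-1-yl)phenyl]prop-2-en-1-one F2 (the same compound as A2). F2 is then closed to 16 by an intramolecular oxa-Michael addition under a quinidine- or quinine-derived bifunctional thiourea (the pseudoenantiomer that gives 2S), with preparative chromatography on a chiral phase if the selectivity is insufficient.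

**Step 1.** Over-alkylation (geminal dialkylation with dearomatisation), O-alkylation and incomplete alkylation are all open to the ambident polyanion, so material is expected to be lost. The fallback replaces direct C-alkylation by two O-to-C sigmatropic relays from the para oxygen, sets out from 1 and returns at 2.
- Copper-assisted alkylation of the only non-chelated hydroxyl with 3-chloro-3-methylbut-1-yne (K2CO3, KI, CuI, acetone) gives 1-{2,6-dihydroxy-4-[(2-methylbut-3-yn-2-yl)oxy]phenyl}ethan-1-one F3.
- Lindlar semihydrogenation gives 1-{2,6-dihydroxy-4-[(2-methylbut-3-en-2-yl)oxy]phenyl}ethan-1-one F4.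
- Warming in toluene triggers the Claisen shift to either of the two equivalent ortho carbons and gives 1-[2,4,6-trihydroxy-3-(3-methylbut-2-en-1-yl)phenyl]ethan-1-one F5.
- The same three operations are repeated through 1-{2,6-dihydroxy-3-(3-methylbut-2-en-1-yl)-4-[(2-methylbut-3-yn-2-yl)oxy]phenyl}ethan-1-one F6 and 1-{2,6-dihydroxy-3-(3-methylbut-2-en-1-yl)-4-[(2-methylbut-3-en-2-yl)oxy]phenyl}ethan-1-one F7.
- In F7 the only free ortho carbon is C5, so the second shift gives 2.

**Step 3.** The acid needed for ring closure and amine loss may also cleave the acetal groups, above all the one peri to the carbonyl, and elimination from the aminal may stall. The fallback builds C2 by a formate Claisen condensation, sets out from 3 and returns at 5. NaH and ethyl formate in THF should give 2-hydroxy-5,7-bis(methoxymethoxy)-6,8-bis(3-methylbut-2-en-1-yl)-2,3-dihydro-4H-chromen-4-one F8, the cyclic hemiacetal of the β-keto aldehyde. F8 is dehydrated without protic acid (MsCl, Et3N, CH2Cl2, 0 °C) to 5.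

**Step 6.** The phenoxide may attack the primary terminus of the π-allyl complex, or palladium may re-ionise the tertiary ether to the linear isomer; slow insertion into the C–Br bond is a lesser risk. The fallback avoids π-allyl chemistry, sets out from 8 and returns at 9. Copper-catalysed O-alkylation with 3-chloro-3-methylbut-1-yne (DBU, CuCl2 cat., MeCN, 0 °C) should give 4-bromo-2-(methoxymethoxy)-1-[(2-methylbut-3-yn-2-yl)oxy]benzene F9, and Lindlar semihydrogenation (H2, Pd/CaCO3/Pb, quinoline, EtOAc) gives 9.

**Step 11.** Protonation of a prenyl alkene and capture of the tertiary cation by a freshly freed neighbouring hydroxyl (most exposed: O7 between two prenyl groups) would give chromans. The fallback replaces protic solvolysis by an aprotic acetal-to-silyl-ether exchange, so that no free phenol and Brønsted acid coexist; it sets out from 16 and returns at 17. TMSOTf and 2,2′-bipyridyl in MeCN at 0 °C should give (2S)-2-[4-methoxy-5-(3-methylbut-2-en-1-yl)-3-(trimethylsilyloxy)phenyl]-6,8-bis(3-methylbut-2-en-1-yl)-5,7-bis(trimethylsilyloxy)-2,3-dihydro-4H-chromen-4-one F10, and neutral aqueous hydrolysis gives 17.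

## Further compounds

F1 | step 10 | 4-methoxy-3-(methoxymethoxy)-5-(3-methylbut-2-en-1-yl)benzaldehyde | COCOc1cc(C=O)cc(CC=C(C)C)c1OC
F2 | step 10 | (E)-1-[2-hydroxy-4,6-bis(methoxymethoxy)-3,5-bis(3-methylbut-2-en-1-yl)phenyl]-3-[4-methoxy-3-(methoxymethoxy)-5-(3-methylbut-2-en-1-yl)phenyl]prop-2-en-1-one | COCOc1cc(/C=C/C(=O)c2c(O)c(CC=C(C)C)c(OCOC)c(CC=C(C)C)c2OCOC)cc(CC=C(C)C)c1OC
F3 | step 1 | 1-{2,6-dihydroxy-4-[(2-methylbut-3-yn-2-yl)oxy]phenyl}ethan-1-one | CC(=O)c1c(O)cc(OC(C)(C)C#C)cc1O
F4 | step 1 | 1-{2,6-dihydroxy-4-[(2-methylbut-3-en-2-yl)oxy]phenyl}ethan-1-one | CC(=O)c1c(O)cc(OC(C)(C)C=C)cc1O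
F5 | step 1 | 1-[2,4,6-trihydroxy-3-(3-methylbut-2-en-1-yl)phenyl]ethan-1-one | CC(=O)c1c(O)cc(O)c(CC=C(C)C)c1O
F6 | step 1 | 1-{2,6-dihydroxy-3-(3-methylbut-2-en-1-yl)-4-[(2-methylbut-3-yn-2-yl)oxy]phenyl}ethan-1-one | CC(=O)c1c(O)cc(OC(C)(C)C#C)c(CC=C(C)C)c1O
F7 | step 1 | 1-{2,6-dihydroxy-3-(3-methylbut-2-en-1-yl)-4-[(2-methylbut-3-en-2-yl)oxy]phenyl}ethan-1-one | CC(=O)c1c(O)cc(OC(C)(C)C=C)c(CC=C(C)C)c1O
F8 | step 3 | 2-hydroxy-5,7-bis(methoxymethoxy)-6,8-bis(3-methylbut-2-en-1-yl)-2,3-dihydro-4H-chromen-4-one | O=C1CC(O)Oc2c(CC=C(C)C)c(OCOC)c(CC=C(C)C)c(OCOC)c12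
F9 | step 6 | 4-bromo-2-(methoxymethoxy)-1-[(2-methylbut-3-yn-2-yl)oxy]benzene | COCOc1cc(Br)ccc1OC(C)(C)C#C
F10 | step 11 | (2S)-2-[4-methoxy-5-(3-methylbut-2-en-1-yl)-3-(trimethylsilyloxy)phenyl]-6,8-bis(3-methylbut-2-en-1-yl)-5,7-bis(trimethylsilyloxy)-2,3-dihydro-4H-chromen-4-one | COc1c(O[Si](C)(C)C)cc([C@@H]2CC(=O)c3c(O[Si](C)(C)C)c(CC=C(C)C)c(O[Si](C)(C)C)c(CC=C(C)C)c3O2)cc1CC=C(C)C
A1 | alternative 1 | 4-methoxy-3-(methoxymethoxy)-5-(3-methylbut-2-en-1-yl)benzaldehyde | COCOc1cc(C=O)cc(CC=C(C)C)c1OC
A2 | alternative 1 | (E)-1-[2-hydroxy-4,6-bis(methoxymethoxy)-3,5-bis(3-methylbut-2-en-1-yl)phenyl]-3-[4-methoxy-3-(methoxymethoxy)-5-(3-methylbut-2-en-1-yl)phenyl]prop-2-en-1-one | COCOc1cc(/C=C/C(=O)c2c(O)c(CC=C(C)C)c(OCOC)c(CC=C(C)C)c2OCOC)cc(CC=C(C)C)c1OC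
A3 | alternative 2 | (3R)-3-hydroxy-1-[2-hydroxy-4,6-bis(methoxymethoxy)-3,5-bis(3-methylbut-2-en-1-yl)phenyl]-3-[4-methoxy-3-(methoxymethoxy)-5-(3-methylbut-2-en-1-yl)phenyl]propan-1-one | COCOc1cc([C@H](O)CC(=O)c2c(O)c(CC=C(C)C)c(OCOC)c(CC=C(C)C)c2OCOC)cc(CC=C(C)C)c1OC
A4 | alternative 3 | 2-[4-methoxy-3-(methoxymethoxy)-5-(3-methylbut-2-en-1-yl)phenyl]-5,7-bis(methoxymethoxy)-6,8-bis(3-methylbut-2-en-1-yl)-4H-chromen-4-one | COCOc1cc(-c2cc(=O)c3c(OCOC)c(CC=C(C)C)c(OCOC)c(CC=C(C)C)c3o2)cc(CC=C(C)C)c1OC
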